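**Strategy**

The bicyclo[3.3.1]nonane is cut at C7–C8 and C1–C2. The plan rests on a polarity match in ring B: C8, the gem-dimethyl carbon, lies β to the bridging C9 carbonyl, and C7 lies β to a carboxyl carbon once its prenyl group is carried as an acetate arm. Reductive union of these two like-polarised positions leaves an enolate at bridgehead C1, where ring A needs a nucleophile to reach C2. One cascade thus closes both six-membered rings of an acyclic ketone and sets C7 and C1 from the single preset centre C5, a quaternary carbon bearing geranyl, a crotonate arm, an (E)-β-methoxyacrylate and a 2-geranyl-3-methylbut-2-enoyl group.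

Key step: step 9

Core numbering used below: C1 and C5 are the bridgeheads (C1 beside C8, C5 beside C6), C2–C4 is the three-carbon bridge (ring A = C1–C5 plus C9), C6–C8 the second bridge (ring B), C9 the bridging ketone. Geranyl = (2E)-3,7-dimethylocta-2,6-dien-1-yl.

Assumption: the target is one enol tautomer of a 2,4-dione and is obtained as the equilibrating tautomers; in step 8 the (S)-ammonium salt is written as the antipode that gives (4R)-15, to be confirmed by correlation in the first run, the (R)-salt being used otherwise.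

**Route**

Step 1
Reactants: 1 methyl acetoacetate; 2 geranyl bromide
Product: 4 methyl (6E)-7,11-dimethyl-3-oxododeca-6,10-dienoate, via acetoacetate dianion 3 (not isolated)
Conditions: NaH, THF, 0 °C; n-BuLi, 0 °C; then 2, 0 °C → rt; 1 M HCl
Reagents that add atoms: none
Why: Alkylation of the acetoacetate dianion, in which the terminal carbanion is the more reactive site and displaces the allylic bromide by SN2, so the geranyl group enters at the γ-carbon with its E-alkene intact and no stereocentre is formed.

Step 2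
Reactants: 4 methyl (6E)-7,11-dimethyl-3-oxododeca-6,10-dienoate
Product: 5 methyl (2E,6E)-3-methoxy-7,11-dimethyldodeca-2,6,10-trienoate
Conditions: HC(OMe)3, p-TsOH·H2O (cat.), MeOH, rt; K2CO3 quench
Reagents that add atoms: trimethyl orthoformate, COC(OC)OC
Why: Acid-catalysed enol ether formation (ketalisation, then loss of methanol) gives the conjugated β-methoxy enoate, and under these equilibrating conditions the E isomer with the carbon chain cis to the ester is the thermodynamic product, which is the geometry ring A closure in step 9 requires.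

Step 3
Reactants: 6 ethyl 3-methylbut-2-enoate; 2 geranyl bromide
Product: 8 ethyl (4E)-5,9-dimethyl-2-(prop-1-en-2-yl)deca-4,8-dienoate (racemic), via lithium dienolate 7 (not isolated)
Conditions: LiN(i-Pr)2, THF–DMPU, −78 °C; then 2, −78 → 0 °C
Reagents that add atoms: none
Why: Deconjugative α-alkylation of a dienolate, in which γ-deprotonation of the senecioate and kinetic SN2 attack through the α-carbon attach the geranyl group next to the ester; the stereocentre formed is racemic and is erased in step 4.

Step 4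
Reactants: 8 ethyl (4E)-5,9-dimethyl-2-(prop-1-en-2-yl)deca-4,8-dienoate
Product: 9 ethyl (4E)-5,9-dimethyl-2-(propan-2-ylidene)deca-4,8-dienoate
Conditions: NaOEt (0.3 equiv), EtOH, reflux
Reagents that add atoms: none
Why: Base-catalysed prototropic isomerisation under thermodynamic control should move the isopropenyl double bond into conjugation as the tetrasubstituted enoate, and residual 8 is separated by chromatography and recycled.

Step 5
Reactants: 9 ethyl (4E)-5,9-dimethyl-2-(propan-2-ylidene)deca-4,8-dienoate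
Product: 10 (4E)-5,9-dimethyl-2-(propan-2-ylidene)deca-4,8-dienoic acid
Conditions: KOH, EtOH–H2O, reflux; then 1 M HCl, 0 °C
Reagents that add atoms: potassium hydroxide, [K+].[OH-]
Why: Ester saponification by acyl–oxygen cleavage; once the carboxylate is formed it is not deprotonated further, so the double bond should stay in conjugation.

Step 6
Reactants: 10 (4E)-5,9-dimethyl-2-(propan-2-ylidene)deca-4,8-dienoic acid
Product: 11 (4E)-5,9-dimethyl-2-(propan-2-ylidene)deca-4,8-dienoyl chloride
Conditions: 1-chloro-N,N,2-trimethylprop-1-en-1-amine, CH2Cl2, 0 °C → rt; used crude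
Reagents that add atoms: 1-chloro-N,N,2-trimethylprop-1-en-1-amine, CC(C)=C(Cl)N(C)C
Why: Conversion of the acid into its chloride with an α-chloroenamine takes place under neutral conditions without free HCl, which protects the two trisubstituted alkenes.

Step 7
Reactants: 5 methyl (2E,6E)-3-methoxy-7,11-dimethyldodeca-2,6,10-trienoate; 11 (4E)-5,9-dimethyl-2-(propan-2-ylidene)deca-4,8-dienoyl chloride
Product: 13 methyl (2E)-4,6-digeranyl-3-methoxy-7-methyl-5-oxoocta-2,6-dienoate (racemic), via silyl ketene acetal 12 (not isolated)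
Conditions: 5, LiN(i-Pr)2, THF, −78 °C; Me3SiCl; evaporate, filter through pentane; then 11, CH2Cl2, −78 → 20 °C; used promptly
Reagents that add atoms: none
Why: Vinylogous Mukaiyama-type acylation, in which the 1,3-dialkoxy-1-silyloxydiene 12 reacts with the acid chloride at its γ-terminus and so avoids the α-attack and proton-transfer problems of the lithium dienolate; the conjugated E-enol ether is restored on loss of the silyl group, and the new stereocentre (C5 of the core) is racemic and becomes quaternary in step 8.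

Step 8
Reactants: 13 methyl (2E)-4,6-digeranyl-3-methoxy-7-methyl-5-oxoocta-2,6-dienoate; 14 methyl (2E)-4-bromobut-2-enoate
Product: 15 methyl (2E,4R)-4,6-digeranyl-3-methoxy-4-[(2E)-4-methoxy-4-oxobut-2-en-1-yl]-7-methyl-5-oxoocta-2,6-dienoate
Conditions: (S)-4,4-dibutyl-2,6-bis(3,4,5-trifluorophenyl)-4,5-dihydro-3H-dinaphtho[2,1-c:1',2'-e]azepinium bromide (5 mol%), CsOH·H2O (solid), toluene, −40 °C
Reagents that add atoms: none
Why: Asymmetric phase-transfer alkylation, in which the doubly stabilised enolate of 13 enters toluene as an ion pair with the C2-symmetric chiral ammonium cation and attacks the allylic bromide by SN2 through C5 (the carbon α to the ketone) on the face the catalyst leaves open, which should set the quaternary centre as 4R, while solid base at low temperature spares the methyl esters and limits lactonisation of the enolate.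

Step 9
Reactants: 15 methyl (2E,4R)-4,6-digeranyl-3-methoxy-4-[(2E)-4-methoxy-4-oxobut-2-en-1-yl]-7-methyl-5-oxoocta-2,6-dienoate
Product: 17 methyl 2-[(1R,5S,7S)-1,5-digeranyl-4-methoxy-8,8-dimethyl-2,9-dioxobicyclo[3.3.1]non-3-en-7-yl]acetate, via samarium bis(enolate) 16 (not isolated)
Conditions: SmI2 (2.2 equiv) and HMPA (8 equiv) added slowly to 15, THF (0.01 M), −78 → 0 °C, no proton source; then aq. NH4Cl
Reagents that add atoms: none
Why: Proposed new method: SmI2–HMPA transfers one electron to the C9 carbonyl of the tetrasubstituted enone; the delocalised radical anion carries spin at the tertiary β-carbon C8, which adds to the unhindered enoate β-carbon C7 (6-exo-trig, ring B), a second electron turns the α-ester radical into a samarium ester enolate, and in bis(enolate) 16 the C1=C9 ketone enolate attacks the methoxyacrylate ester carbon C2 (6-enolendo-exo-trig Dieckmann closure, ring A) with loss of samarium-bound methoxide. Precedent stops at reductive hydrocyclisations that join the β-carbons of a tethered enone and enoate (SmI2 or cathode) and at radical–polar crossover sequences whose enolate is trapped in an aldol or acyl-transfer step; a β,β-coupling that hands a fully substituted bridgehead enolate straight to an ester is not established. C7 is set in the first closure relative to the preset C5: in the half-chair transition state the enoate lies equatorial and the α-branched methoxyacrylate arm should take the pseudoaxial site on C5 to avoid allylic 1,2-strain with the bulky HMPA-solvated O–Sm group on C9, which puts the C7 chain trans to that arm (7-exo). C1 is then fixed by the bridge, since the pseudoaxial arm can reach only one face of the enolate. The step needs enone-first electron transfer (the ketone is the better ligand and acceptor for divalent samarium and the β-methoxyacrylate is too electron-rich to be reduced), C- rather than O-acylation (trivalent samarium stays on the enolate oxygen) and no Claisen attack on the side-chain ester, the last secured by omitting a proton source so that this ester remains masked as its own enolate until work-up. Because the enol ether was made as its E isomer in step 2, the ester carbonyl C2 already sits on the same side of the C3=C4 bond as C5 and needs no isomerisation before ring A closes.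

Step 10
Reactants: 17 methyl 2-[(1R,5S,7S)-1,5-digeranyl-4-methoxy-8,8-dimethyl-2,9-dioxobicyclo[3.3.1]non-3-en-7-yl]acetate
Product: 18 2-[(1R,5S,7S)-1,5-digeranyl-4-methoxy-8,8-dimethyl-2,9-dioxobicyclo[3.3.1]non-3-en-7-yl]acetic acid
Conditions: LiOH·H2O, THF–MeOH–H2O, 0 °C → rt; then 1 M HCl, 0 °C
Reagents that add atoms: lithium hydroxide, [Li+].[OH-]
Why: Saponification of the unhindered primary methyl ester at room temperature, conditions under which the vinylogous methyl ester of ring A (which needs hot hydroxide) and the two non-enolisable, neopentyl ketones should not react.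

Step 11
Reactants: 18 2-[(1R,5S,7S)-1,5-digeranyl-4-methoxy-8,8-dimethyl-2,9-dioxobicyclo[3.3.1]non-3-en-7-yl]acetic acid
Product: 19 S-ethyl 2-[(1R,5S,7S)-1,5-digeranyl-4-methoxy-8,8-dimethyl-2,9-dioxobicyclo[3.3.1]non-3-en-7-yl]ethanethioate
Conditions: EtSH, EDC·HCl, DMAP (cat.), CH2Cl2, 0 °C → rt
Reagents that add atoms: ethanethiol, CCS
Why: Carbodiimide-mediated (Steglich-type) thioesterification activates the acid as its O-acylisourea and acylpyridinium ion, which the thiol intercepts, and no stereocentre is touched.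

Step 12
Reactants: 19 S-ethyl 2-[(1R,5S,7S)-1,5-digeranyl-4-methoxy-8,8-dimethyl-2,9-dioxobicyclo[3.3.1]non-3-en-7-yl]ethanethioate
Product: 20 2-[(1R,5S,7S)-1,5-digeranyl-4-methoxy-8,8-dimethyl-2,9-dioxobicyclo[3.3.1]non-3-en-7-yl]acetaldehyde
Conditions: Et3SiH, 10% Pd/C, acetone, rt
Reagents that add atoms: none
Why: Fukuyama reduction, in which zerovalent palladium inserts into the C–S bond and the silane delivers hydride, gives the aldehyde under neutral conditions that should leave both ketones, the vinylogous ester and the trisubstituted alkenes alone, a selectivity a hydride reagent could not guarantee here.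

Step 13
Reactants: 20 2-[(1R,5S,7S)-1,5-digeranyl-4-methoxy-8,8-dimethyl-2,9-dioxobicyclo[3.3.1]non-3-en-7-yl]acetaldehyde
Product: 21 (1R,5S,7R)-1,5-digeranyl-4-methoxy-8,8-dimethyl-7-(3-methylbut-2-en-1-yl)bicyclo[3.3.1]non-3-ene-2,9-dione
Conditions: i-PrPPh3I, n-BuLi, THF, 0 °C; then 20, −78 → 0 °C
Reagents that add atoms: isopropyltriphenylphosphonium iodide, CC(C)[P+](c1ccccc1)(c1ccccc1)c1ccccc1.[I-]
Why: Wittig olefination with the non-stabilised isopropylidene ylide turns the aldehyde into the prenyl group, the aldehyde reacting far faster than the two hindered ketones, and C7 is not epimerisable.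

Step 14
Reactants: 22 3,4-dihydroxybenzoic acid
Product: 24 3,4-bis[(tert-butyldimethylsilyl)oxy]benzoic acid, via silyl ester 23 (not isolated)
Conditions: TBSCl, imidazole, DMF, rt; then AcOH–THF–H2O, rt
Reagents that add atoms: tert-butyldimethylsilyl chloride, CC(C)(C)[Si](C)(C)Cl
Why: Silylation of all three hydroxyl groups and selective hydrolysis of the far more labile silyl ester leave the two aryl silyl ethers in place.

Step 15
Reactants: 24 3,4-bis[(tert-butyldimethylsilyl)oxy]benzoic acid
Product: 25 3,4-bis[(tert-butyldimethylsilyl)oxy]benzoyl chloride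
Conditions: 1-chloro-N,N,2-trimethylprop-1-en-1-amine, CH2Cl2, 0 °C → rt; used crude
Reagents that add atoms: 1-chloro-N,N,2-trimethylprop-1-en-1-amine, CC(C)=C(Cl)N(C)C
Why: Neutral acid chloride formation with the α-chloroenamine avoids HCl and so keeps the aryl silyl ethers.

Step 16
Reactants: 21 (1R,5S,7R)-1,5-digeranyl-4-methoxy-8,8-dimethyl-7-(3-methylbut-2-en-1-yl)bicyclo[3.3.1]non-3-ene-2,9-dione; 25 3,4-bis[(tert-butyldimethylsilyl)oxy]benzoyl chloride
Product: 27 (1S,5S,7R)-3-{3,4-bis[(tert-butyldimethylsilyl)oxy]benzoyl}-1,5-digeranyl-4-methoxy-8,8-dimethyl-7-(3-methylbut-2-en-1-yl)bicyclo[3.3.1]non-3-ene-2,9-dione, via C3-lithio derivative 26 (not isolated)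
Conditions: lithium 2,2,6,6-tetramethylpiperidide, THF, −78 °C; then 25, −78 → −40 °C
Reagents that add atoms: none
Why: Directed lithiation of the β-methoxy enone at C3, its only acidic site now that both bridgeheads are quaternary, followed by C-acylation of the vinyllithium with the aroyl chloride, a sequence established for O-methylated bicyclo[3.3.1]nonane-2,4,9-triones; the stereocentres are not involved.

Step 17
Reactants: 27 (1S,5S,7R)-3-{3,4-bis[(tert-butyldimethylsilyl)oxy]benzoyl}-1,5-digeranyl-4-methoxy-8,8-dimethyl-7-(3-methylbut-2-en-1-yl)bicyclo[3.3.1]non-3-ene-2,9-dione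
Product: 28 (1S,5S,7R)-3-(3,4-dihydroxybenzoyl)-1,5-digeranyl-4-hydroxy-8,8-dimethyl-7-(3-methylbut-2-en-1-yl)bicyclo[3.3.1]non-3-ene-2,9-dione (CNP0178719.1)
Conditions: LiOH, H2O–1,4-dioxane (degassed), 80 °C, Ar; then 1 M HCl, 0 °C
Reagents that add atoms: lithium hydroxide, [Li+].[OH-]
Why: Hydroxide adds to C4 of the doubly activated enol ether and expels methoxide (addition–elimination hydrolysis of the vinylogous ester) and also cleaves the base-labile aryl silyl ethers, and cold acidification of the degassed solution should release the enol and the catechol without acid-induced cyclisation onto the prenyl groups.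

**Compound list**

1 | methyl acetoacetate | COC(=O)CC(C)=O | starting material
2 | geranyl bromide, (2E)-1-bromo-3,7-dimethylocta-2,6-diene | CC(C)=CCC/C(C)=C/CBr | starting material
3 | sodium lithium dianion of methyl acetoacetate | [Na+].[Li+].COC([O-])=CC([O-])=C | intermediate
4 | methyl (6E)-7,11-dimethyl-3-oxododeca-6,10-dienoate | COC(=O)CC(=O)CC/C=C(\C)CCC=C(C)C | intermediate
5 | methyl (2E,6E)-3-methoxy-7,11-dimethyldodeca-2,6,10-trienoate | COC(=O)/C=C(/OC)CC/C=C(\C)CCC=C(C)C | intermediate
6 | ethyl 3-methylbut-2-enoate | CCOC(=O)C=C(C)C | starting material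
7 | lithium dienolate of ethyl 3-methylbut-2-enoate | [Li+].CCOC([O-])=CC(C)=C | intermediate
8 | ethyl (4E)-5,9-dimethyl-2-(prop-1-en-2-yl)deca-4,8-dienoate (racemic) | CCOC(=O)C(C/C=C(\C)CCC=C(C)C)C(C)=C | intermediate
9 | ethyl (4E)-5,9-dimethyl-2-(propan-2-ylidene)deca-4,8-dienoate | CCOC(=O)C(C/C=C(\C)CCC=C(C)C)=C(C)C | intermediate
10 | (4E)-5,9-dimethyl-2-(propan-2-ylidene)deca-4,8-dienoic acid | OC(=O)C(C/C=C(\C)CCC=C(C)C)=C(C)C | intermediate
11 | (4E)-5,9-dimethyl-2-(propan-2-ylidene)deca-4,8-dienoyl chloride | ClC(=O)C(C/C=C(\C)CCC=C(C)C)=C(C)C | intermediate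
12 | trimethylsilyl ketene acetal of 5, (6E)-1,3-dimethoxy-7,11-dimethyl-1-(trimethylsilyloxy)dodeca-1,3,6,10-tetraene (C1=C2 and C3=C4 as formed) | COC(O[Si](C)(C)C)=CC(OC)=CC/C=C(\C)CCC=C(C)C | intermediate
13 | methyl (2E)-4,6-digeranyl-3-methoxy-7-methyl-5-oxoocta-2,6-dienoate (racemic at C4) | COC(=O)/C=C(/OC)C(C/C=C(\C)CCC=C(C)C)C(=O)C(C/C=C(\C)CCC=C(C)C)=C(C)C | intermediate
14 | methyl (2E)-4-bromobut-2-enoate | COC(=O)/C=C/CBr | starting material
15 | methyl (2E,4R)-4,6-digeranyl-3-methoxy-4-[(2E)-4-methoxy-4-oxobut-2-en-1-yl]-7-methyl-5-oxoocta-2,6-dienoate | CC(C)=CCC/C(C)=C/C[C@](C/C=C/C(=O)OC)(/C(OC)=C\C(=O)OC)C(=O)C(C/C=C(\C)CCC=C(C)C)=C(C)C | intermediate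
16 | bis(diiodosamarium) enolate after closure of ring B: cyclohex-1-en-1-olate (C9–O–SmI2, C1=C9) with geranyl on C1 and C5, the (E)-methoxyacrylate arm on C5, gem-dimethyl C8 and, on C7, the ester enolate CH=C(OMe)O–SmI2; C5 and C7 as in 17 | CC(C)=CCC/C(C)=C/C[C@@]1(/C(OC)=C\C(=O)OC)C[C@@H](C=C(OC)O[Sm](I)I)C(C)(C)C(C/C=C(\C)CCC=C(C)C)=C1O[Sm](I)I | intermediate
17 | methyl 2-[(1R,5S,7S)-1,5-digeranyl-4-methoxy-8,8-dimethyl-2,9-dioxobicyclo[3.3.1]non-3-en-7-yl]acetate (C7 chain cis to the C5 geranyl, trans to the C2–C4 bridge) | CC(C)=CCC/C(C)=C/C[C@]12C[C@@H](CC(=O)OC)C(C)(C)[C@](C/C=C(\C)CCC=C(C)C)(C(=O)C=C1OC)C2=O | intermediate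
18 | 2-[(1R,5S,7S)-1,5-digeranyl-4-methoxy-8,8-dimethyl-2,9-dioxobicyclo[3.3.1]non-3-en-7-yl]acetic acid | CC(C)=CCC/C(C)=C/C[C@]12C[C@@H](CC(=O)O)C(C)(C)[C@](C/C=C(\C)CCC=C(C)C)(C(=O)C=C1OC)C2=O | intermediate
19 | S-ethyl 2-[(1R,5S,7S)-1,5-digeranyl-4-methoxy-8,8-dimethyl-2,9-dioxobicyclo[3.3.1]non-3-en-7-yl]ethanethioate | CC(C)=CCC/C(C)=C/C[C@]12C[C@@H](CC(=O)SCC)C(C)(C)[C@](C/C=C(\C)CCC=C(C)C)(C(=O)C=C1OC)C2=O | intermediate
20 | 2-[(1R,5S,7S)-1,5-digeranyl-4-methoxy-8,8-dimethyl-2,9-dioxobicyclo[3.3.1]non-3-en-7-yl]acetaldehyde | CC(C)=CCC/C(C)=C/C[C@]12C[C@@H](CC=O)C(C)(C)[C@](C/C=C(\C)CCC=C(C)C)(C(=O)C=C1OC)C2=O | intermediate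
21 | (1R,5S,7R)-1,5-digeranyl-4-methoxy-8,8-dimethyl-7-(3-methylbut-2-en-1-yl)bicyclo[3.3.1]non-3-ene-2,9-dione | CC(C)=CCC/C(C)=C/C[C@]12C[C@@H](CC=C(C)C)C(C)(C)[C@](C/C=C(\C)CCC=C(C)C)(C(=O)C=C1OC)C2=O | intermediate
22 | 3,4-dihydroxybenzoic acid | OC(=O)c1ccc(O)c(O)c1 | starting material
23 | tert-butyldimethylsilyl 3,4-bis[(tert-butyldimethylsilyl)oxy]benzoate | CC(C)(C)[Si](C)(C)OC(=O)c1ccc(O[Si](C)(C)C(C)(C)C)c(O[Si](C)(C)C(C)(C)C)c1 | intermediate
24 | 3,4-bis[(tert-butyldimethylsilyl)oxy]benzoic acid | OC(=O)c1ccc(O[Si](C)(C)C(C)(C)C)c(O[Si](C)(C)C(C)(C)C)c1 | intermediate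
25 | 3,4-bis[(tert-butyldimethylsilyl)oxy]benzoyl chloride | ClC(=O)c1ccc(O[Si](C)(C)C(C)(C)C)c(O[Si](C)(C)C(C)(C)C)c1 | intermediate
26 | (1R,5S,7R)-1,5-digeranyl-3-lithio-4-methoxy-8,8-dimethyl-7-(3-methylbut-2-en-1-yl)bicyclo[3.3.1]non-3-ene-2,9-dione | CC(C)=CCC/C(C)=C/C[C@]12C[C@@H](CC=C(C)C)C(C)(C)[C@](C/C=C(\C)CCC=C(C)C)(C(=O)C([Li])=C1OC)C2=O | intermediate
27 | (1S,5S,7R)-3-{3,4-bis[(tert-butyldimethylsilyl)oxy]benzoyl}-1,5-digeranyl-4-methoxy-8,8-dimethyl-7-(3-methylbut-2-en-1-yl)bicyclo[3.3.1]non-3-ene-2,9-dione | CC(C)=CCC/C(C)=C/C[C@]12C[C@@H](CC=C(C)C)C(C)(C)[C@](C/C=C(\C)CCC=C(C)C)(C(=O)C(C(=O)c3ccc(O[Si](C)(C)C(C)(C)C)c(O[Si](C)(C)C(C)(C)C)c3)=C1OC)C2=O | intermediate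
28 | (1S,5S,7R)-3-(3,4-dihydroxybenzoyl)-1,5-digeranyl-4-hydroxy-8,8-dimethyl-7-(3-methylbut-2-en-1-yl)bicyclo[3.3.1]non-3-ene-2,9-dione (CNP0178719.1) | CC(C)=CCC/C(C)=C/C[C@]12C[C@@H](CC=C(C)C)C(C)(C)[C@](C/C=C(\C)CCC=C(C)C)(C(=O)C(C(=O)c3ccc(O)c(O)c3)=C1O)C2=O | target

**Step count**

Total step count: 17.
Longest linear sequence: 13 steps (from 6: steps 3–13, 16 and 17).

**Steps most likely to fail**

1. Step 9 (proposed new method). Electron transfer may go to the crotonate instead of the twisted enone, whose β-radical would then close onto the C5 geranyl alkene or simply be saturated. The first closure may show poor facial selectivity at C7. The cascade may also stall after ring B, because the hindered C1 enolate acylates slowly or on oxygen. Fallback with known chemistry, setting out from 15 and coming back at 17: the two bonds are made in separate, established operations. Reductive cyclisation of the enone–enoate pair in the presence of a proton donor (SmI2, HMPA, t-BuOH, THF, −78 °C, or cathodic hydrocyclisation) stops at the monocyclic keto diester methyl (2E)-3-[1,3-digeranyl-5-(2-methoxy-2-oxoethyl)-4,4-dimethyl-2-oxocyclohexyl]-3-methoxyprop-2-enoate F1, whose C7 epimers are separated. A base-mediated Dieckmann condensation (KOt-Bu, THF, 0 °C, cold quench) through the regenerated C1 ketone enolate then closes ring A to 17.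

2. Step 8. Enantioselectivity may be insufficient, because the acyclic enolate can react through two geometries in a loose ion pair. Lactonisation of the enolate onto the cis ester and Michael-initiated cyclopropanation by the bromocrotonate are further competing processes. Fallback, setting out from 13 and coming back at 15: alkylation without chiral control (K2CO3, Bu4NBr cat., MeCN, rt) gives the racemic precursor methyl (2E)-4,6-digeranyl-3-methoxy-4-[(2E)-4-methoxy-4-oxobut-2-en-1-yl]-7-methyl-5-oxoocta-2,6-dienoate F2. This is resolved by preparative chromatography on a chiral stationary phase into 15 and its (4S)-enantiomer F3, which is discarded.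

3. Step 7. The hindered acid chloride may acylate the dienoxysilane at the wrong terminus (α-carbon or oxygen), or the product may cyclise to a 2-pyranone during isolation. Fallback, setting out from 9 (with 12 made from 5 as in step 7) and coming back at 13: the C5–C9 bond is made by an aldol addition instead of an acylation. Reduction of 9 with i-Bu2AlH gives (4E)-5,9-dimethyl-2-(propan-2-ylidene)deca-4,8-dien-1-ol F4, and MnO2 oxidation gives (4E)-5,9-dimethyl-2-(propan-2-ylidene)deca-4,8-dienal F5. A BF3·OEt2-mediated vinylogous Mukaiyama aldol addition of 12 to F5, γ-selective for this diene class, gives methyl (2E)-4,6-digeranyl-5-hydroxy-3-methoxy-7-methylocta-2,6-dienoate F6, and Dess–Martin oxidation of the carbinol returns 13.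

Further compounds
F1 | step 9 | methyl (2E)-3-[1,3-digeranyl-5-(2-methoxy-2-oxoethyl)-4,4-dimethyl-2-oxocyclohexyl]-3-methoxyprop-2-enoate (ring carbons 1 and 5 as C5 and C7 of 17, carbon 3 as epimers) | CC(C)=CCC/C(C)=C/C[C@@]1(/C(OC)=C\C(=O)OC)C[C@@H](CC(=O)OC)C(C)(C)C(C/C=C(\C)CCC=C(C)C)C1=O
F2 | step 8 | racemic methyl (2E)-4,6-digeranyl-3-methoxy-4-[(2E)-4-methoxy-4-oxobut-2-en-1-yl]-7-methyl-5-oxoocta-2,6-dienoate | CC(C)=CCC/C(C)=C/CC(C/C=C/C(=O)OC)(/C(OC)=C\C(=O)OC)C(=O)C(C/C=C(\C)CCC=C(C)C)=C(C)C
F3 | step 8 | methyl (2E,4S)-4,6-digeranyl-3-methoxy-4-[(2E)-4-methoxy-4-oxobut-2-en-1-yl]-7-methyl-5-oxoocta-2,6-dienoate | CC(C)=CCC/C(C)=C/C[C@@](C/C=C/C(=O)OC)(/C(OC)=C\C(=O)OC)C(=O)C(C/C=C(\C)CCC=C(C)C)=C(C)C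
F4 | step 7 | (4E)-5,9-dimethyl-2-(propan-2-ylidene)deca-4,8-dien-1-ol | OCC(C/C=C(\C)CCC=C(C)C)=C(C)C
F5 | step 7 | (4E)-5,9-dimethyl-2-(propan-2-ylidene)deca-4,8-dienal | O=CC(C/C=C(\C)CCC=C(C)C)=C(C)C
F6 | step 7 | methyl (2E)-4,6-digeranyl-5-hydroxy-3-methoxy-7-methylocta-2,6-dienoate (diastereomer mixture) | COC(=O)/C=C(/OC)C(C/C=C(\C)CCC=C(C)C)C(O)C(C/C=C(\C)CCC=C(C)C)=C(C)C
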